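The route rests on disconnecting N1–C7a of the pyrrole ring. Because C4, the benzo-ring neighbour of C3a, carries bromine while C7, the benzo-ring neighbour of C7a, is unsubstituted, a 2,4-dibromophenyl ring offers a single ortho C–H. Thermolysis of a vinyl azide therefore closes the pyrrole ring there in one operation and fixes the 4,6-dibromo pattern of the benzo ring. The precursor is methyl (Z)-2-azido-3-(2,4-dibromophenyl)acrylate, made by condensing 2,4-dibromobenzaldehyde with methyl azidoacetate. The C2 ester delivered by the cyclisation blocks C2 during C3 methylsulfenylation and is then exchanged for the last bromine by saponification and bromodecarboxylation.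

Key step: step 2

Remark: methyl azidoacetate is assumed to be purchased and dosed as a solution, and no azide in the route is distilled or heated without solvent.

Step 1
Reactants: 1 2,4-dibromobenzaldehyde; 2 methyl azidoacetate
Product: 4 methyl (Z)-2-azido-3-(2,4-dibromophenyl)prop-2-enoate, via aldol adduct 3 (not isolated)
Conditions: NaOMe (4 equiv), 2 (4 equiv), MeOH, −15 → 0 °C; ice/aq NH4Cl quench
Reagents that add atoms: none
Why: Knoevenagel-type aldol condensation: methoxide deprotonates 2, the azido enolate adds to the aldehyde to give aldol adduct 3, and E1cB loss of hydroxide should deliver the conjugated alkene as the more stable Z isomer (aryl trans to the ester, cis to the azide), the low temperature keeping the azido enolate from losing N2; no stereocentre remains.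

Step 2
Reactants: 4 methyl (Z)-2-azido-3-(2,4-dibromophenyl)prop-2-enoate
Product: 6 methyl 4,6-dibromo-1H-indole-2-carboxylate, via 2H-azirine ester 5 (not isolated)
Conditions: xylenes, 140 °C, slow addition of 4 (final 0.05 M), N2 atmosphere, blast shield
Reagents that add atoms: none
Why: Heating the vinyl azide expels N2 to give a singlet vinyl nitrene that is reversibly stored as 2H-azirine 5; the nitrene nitrogen then bonds to the aryl carbon ortho to the side chain, formally a C–H insertion and in detail a five-atom 6π electrocyclisation onto the arene followed by a 1,5-hydrogen shift that restores aromaticity. This is the Hemetsberger–Knittel indole synthesis, the closest known reaction type being the thermolysis of 2-azido-3-arylacrylates to indole-2-carboxylates. The one new ring, the pyrrole ring, closes by N1–C7a bond formation as a five-membered electrocyclic closure of the N–C=C–C=C unit. No stereocentre is created. The step needs regioselectivity between the two ortho carbons and chemoselectivity towards the C–Br bonds: the ortho carbon that becomes C4 already carries bromine, so only the C–H carbon that becomes C7a can accept nitrogen, while neutral metal-free thermolysis should leave both aryl bromides and the ester untouched and high dilution should suppress bimolecular azirine or nitrene dimerisation.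

Step 3
Reactants: 6 methyl 4,6-dibromo-1H-indole-2-carboxylate; 7 dimethyl disulfide
Product: 9 methyl 4,6-dibromo-3-(methylsulfanyl)-1H-indole-2-carboxylate, via methanesulfenyl chloride 8 (not isolated)
Conditions: 7 (0.6 equiv), SO2Cl2 (0.55 equiv), CH2Cl2, −20 °C, 30 min; then 6, DMF, 0 °C → rt
Reagents that add atoms: none
Why: Electrophilic aromatic substitution (sulfenylation of an indole with a sulfenyl chloride): 8, formed by chlorinolysis of the S–S bond of 7, is attacked by C3, the only free and most nucleophilic position of the pyrrole ring since C2 is occupied by the ester, and loss of HCl restores the indole; the small MeS group should fit beside the C4 bromine.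

Step 4
Reactants: 9 methyl 4,6-dibromo-3-(methylsulfanyl)-1H-indole-2-carboxylate
Product: 10 4,6-dibromo-3-(methylsulfanyl)-1H-indole-2-carboxylic acid
Conditions: LiOH·H2O (3 equiv), THF/MeOH/H2O, 40 °C; acidic work-up (1 M HCl, pH 2)
Reagents that add atoms: lithium hydroxide, [Li+].[OH-]
Why: Saponification by acyl–oxygen cleavage (BAC2): hydroxide adds to the ester carbonyl and expels methoxide, the aryl bromides and the thioether being inert to aqueous LiOH at 40 °C, and acidification should precipitate the free acid.

Step 5
Reactants: 10 4,6-dibromo-3-(methylsulfanyl)-1H-indole-2-carboxylic acid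
Product: 11 2,4,6-tribromo-3-(methylsulfanyl)-1H-indole
Conditions: NBS (1.05 equiv), LiOAc (0.1 equiv), dry DMF, 0 °C → rt, dark
Reagents that add atoms: N-bromosuccinimide, O=C1CCC(=O)N1Br
Why: Ipso-bromodecarboxylation (ionic Hunsdiecker-type halodecarboxylation of an electron-rich heteroaromatic acid): electrophilic bromine adds at the carboxyl-bearing C2, the resulting C3 cation is stabilised by the benzo ring and the sulfur lone pair, and loss of CO2 from the carboxylate restores the indole with bromine at C2.

Compound list
1 | 2,4-dibromobenzaldehyde | O=Cc1ccc(Br)cc1Br | starting material
2 | methyl azidoacetate | COC(=O)CN=[N+]=[N-] | starting material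
3 | methyl 2-azido-3-(2,4-dibromophenyl)-3-hydroxypropanoate (aldol adduct, not isolated; racemic, both diastereomers, both stereocentres lost on elimination) | COC(=O)C(N=[N+]=[N-])C(O)c1ccc(Br)cc1Br | intermediate
4 | methyl (Z)-2-azido-3-(2,4-dibromophenyl)prop-2-enoate (azide and aryl cis across the alkene) | [N-]=[N+]=N/C(C(=O)OC)=C\c1ccc(Br)cc1Br | intermediate
5 | methyl 2-(2,4-dibromophenyl)-2H-azirine-3-carboxylate (not isolated; racemic) | COC(=O)C1=NC1c1ccc(Br)cc1Br | intermediate
6 | methyl 4,6-dibromo-1H-indole-2-carboxylate | COC(=O)c1cc2c(Br)cc(Br)cc2[nH]1 | intermediate
7 | dimethyl disulfide | CSSC | starting material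
8 | methanesulfenyl chloride (not isolated) | CSCl | intermediate
9 | methyl 4,6-dibromo-3-(methylsulfanyl)-1H-indole-2-carboxylate | COC(=O)c1[nH]c2cc(Br)cc(Br)c2c1SC | intermediate
10 | 4,6-dibromo-3-(methylsulfanyl)-1H-indole-2-carboxylic acid | OC(=O)c1[nH]c2cc(Br)cc(Br)c2c1SC | intermediate
11 | 2,4,6-tribromo-3-(methylsulfanyl)-1H-indole | CSc1c(Br)[nH]c2cc(Br)cc(Br)c12 | target

Total step count: 5. Longest linear sequence: 5 steps (1 → 4 → 6 → 9 → 10 → 11).

Steps most likely to fail

Step 5. The electrophile may be consumed at sulfur (bromosulfonium formation followed by Pummerer-type or hydrolytic breakdown), at nitrogen or on the benzo ring instead of at the carboxyl-bearing C2. The ipso adduct may also stall without losing CO2. The fallback separates C–C cleavage from C–Br formation and sets out from acid 10. Silver-catalysed protodecarboxylation (Ag2CO3 10 mol %, AcOH cat., DMSO, 120 °C) should give 4,6-dibromo-3-(methylsulfanyl)-1H-indole F1. Its free C2–H is then brominated by ordinary electrophilic substitution with NBS (1.0 equiv, dry CH2Cl2, −78 → 0 °C), a transformation typical of 3-alkylthioindoles. The fallback returns to the route at target 11.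

Step 3. Attack of the ester-deactivated, peri-hindered C3 on the sulfenyl chloride may be too slow, so that chlorination or N-sulfenylation competes. The fallback reverses both the order of steps and the polarity of the sulfenylation and sets out from ester 6. Saponification (LiOH·H2O, THF/MeOH/H2O, 40 °C, then 1 M HCl) should give 4,6-dibromo-1H-indole-2-carboxylic acid F2. Double deprotonation with NaH (2.5 equiv, DMF, 0 °C) gives an indolide carboxylate dianion that is far more nucleophilic at C3. It should attack dimethyl disulfide 7 directly (rt → 50 °C), and acidification delivers acid 10. The fallback returns to the route at 10 without an extra step.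

Step 1. Base-induced decomposition of the azido enolate (loss of N2) may outrun addition to the ortho-substituted aldehyde, or the condensation may stop at the aldol stage without dehydration. The fallback is a stepwise aldol, activation and elimination sequence that sets out from aldehyde 1 and azidoacetate 2. Addition at −30 °C with NaOMe (1.2 equiv) in MeOH and a cold NH4Cl quench allows aldol adduct 3 to be isolated. Treatment with MsCl and Et3N (CH2Cl2, 0 °C) should give methyl 2-azido-3-(2,4-dibromophenyl)-3-(methylsulfonyloxy)propanoate F3. Excess Et3N or DBU at rt then eliminates the mesylate to the Z azidoacrylate. The fallback returns to the route at 4.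

Step 2 is expected to be dependable, provided the azide is added slowly to the hot solvent.

Further compounds
F1 | step 5 | 4,6-dibromo-3-(methylsulfanyl)-1H-indole | CSc1c[nH]c2cc(Br)cc(Br)c12
F2 | step 3 | 4,6-dibromo-1H-indole-2-carboxylic acid | OC(=O)c1cc2c(Br)cc(Br)cc2[nH]1
F3 | step 1 | methyl 2-azido-3-(2,4-dibromophenyl)-3-(methylsulfonyloxy)propanoate (racemic, both diastereomers) | COC(=O)C(N=[N+]=[N-])C(OS(C)(=O)=O)c1ccc(Br)cc1Br
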